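(The runs were computed with made-up constants; noise was put on by code.)

At late times the summer run still reads 18% L and 62% J at 25.0 h, while the midnight run reads 1% L and 100% J.

in all of them: L 0.011 M

| run | D | remark | time |
|---|---|---|---|
| summer | 1.1 equiv | run made earlier |  |
| midnight | 4.1 equiv | run made earlier |  |
| Sunday's | 1.30 equiv |  | 25 h |
| Friday's | 2.60 equiv |  | 25 h |
| Tuesday's | 5.20 equiv |  | 25 h |

| run | time / h | L / % | J / % |
|---|---|---|---|
| summer | 1.50 | 35 | 49 |
| summer | 5.00 | 24 | 52 |
| summer | 8.00 | 23 | 53 |
| summer | 15.0 | 16 | 58 |
| summer | 20.0 | 20 | 58 |
| summer | 25.0 | 18 | 62 |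
| midnight | 4.00 | 2 | 94 |
| midnight | 8.00 | 2 | 98 |
| midnight | 12.0 | 0 | 98 |
| midnight | 15.0 | 0 | 100 |
| midnight | 20.0 | 0 | 98 |
| midnight | 25.0 | 1 | 100 |

(scatter of a reading: 2 percentage points)

- the numbers in the tables scatter by 2 percentage points (one standard deviation)
- what has gone from L into another species counts as reacted, even if it can come back

* part of the L that has reacted at the end, Sunday's
* part of the L that has reacted at the end, Friday's
* part of the L that has reacted at the end, Tuesday's
* what raising the equivalents of D from its lowest to its highest value here does to the part of the L that has reacted (changes below 5 percentage points count as none) (it rises / no change / it falls)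

Note for the bench: the reckoning here treats full reaction as the large thing and computes only the unreacted L as a correction. Assuming D is the limiting reagent of the summer run, 1.1 equiv over 62% gives 1.77 of D per J: the D price, a reading with the scatter of J. In that run's last reading L makes up 47.4% of what is not J.

Sunday's flask has 1.30 equiv, below the price, so at the end it should hold 73.3% J. If the same share of the remainder stays L, that gives 87.3% reacted. Friday's and Tuesday's charges both stand above the price, so the correction should fall within the scatter there, as it does in the midnight run. Not to touch: the D weighing on Sunday's, since on this reckoning J there follows D.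

The forecast says 90%, 98% and 99.5%, and of more D, it rises; in its words, “The stall fits either a reversible uptake of L by D or D running out through extra consumption”. On Sunday's it stands higher than the reckoning here.

The simulation gives 86.3%, 99.9% and >99.9%; raising D, it rises, by 14 percentage points.

    L + D → G + J (k = 130 M⁻¹ h⁻¹)
    D + G ⇌ E, settled at all times (K = 57000 M⁻¹)
    D + G ⇌ X, settled at all times (K = 28.0 M⁻¹)
    L ⇌ Q (K = 1.10, k = 0.170 h⁻¹)

Sunday's ends 3.7 points under the forecast, with 70.7% J and 0.59% of its D unbound, and its answer shifts by 5 points at 1.08 equiv or 1.54 equiv of D. The neighbour of Friday's, charged with 1.00 equiv of D, takes the same reckoning: its charge over the price gives 56.4% J, and the share of the remainder leaves 20.7% L, so 79.3% reacted. That flask gives 56.5% J and 79.6% reacted, with 20% of its L unbound and 0.51% of its D.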